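## Analysis of the target

Verbenachalcone (21, C31H28O9) contains four isolated benzene rings and no other ring. It is made of two dihydrochalcone halves. Each half is a 2,4-dihydroxyphenyl ketone (ring A) joined by a CH2CH2 bridge to a second arene, and these second arenes, ring B and ring C, are linked by one diaryl ether oxygen. Ring B carries its chain on C1, OCH3 on C3 and the ether oxygen on C4, whereas ring C carries its chain on C1, the ether oxygen on C3 and a free OH on C4. The molecule has no stereocentre and no double-bond geometry, so no stereochemical relationship has to be built; the one stereocentre that the route creates is transient. The sensitive features are five free phenols (two chelated to the ketones), the oxidisable catechol-type oxygenation of rings B and C, and two enolisable aryl ketones that must survive a reductive final step. The difficulty is the ether: both of its carbons have an ortho oxygen substituent, both rings are electron-rich, and the halves are nearly identical. The bridge position (para to the chain in ring B, meta in ring C) and the OCH3/OH pair must therefore be distinguished without any electronic bias. The strategy rests on the 1,3,4-pattern of ring B: C3 (oxygen), C4 (aryloxy) and C1 (alkyl, para to C4) correspond to C1, C2 and C5 of a 2-aryloxy-5-alkylcyclohex-2-en-1-one. That enone becomes ring B by loss of two hydrogens and O-methylation, so the C4–O bond can be made by SN2 at an sp3 carbon before ring B exists.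

## Retrosynthetic reasoning

**21 ⇒ 20.** The five O–H bonds are masked as five benzyl ethers. One protecting group for all phenols keeps the endgame to a single neutral hydrogenolysis. That reducing last step would also saturate any chain that an earlier oxidation had dehydrogenated by accident.

**20 ⇒ 19.** The O–CH3 bond on C3 of ring B is cut. In 19 this oxygen is the only free phenol, because the ring C oxygen is benzylated and the ring B oxygen was a carbonyl until one step earlier. The OCH3/OH distinction between the two similar rings therefore needs no selective protection.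

**19 ⇒ 18.** Two hydrogens are added back to ring B, giving the cyclohexenone 18. Its carbonyl carbon is C3 of ring B, its aryloxy-bearing alkene carbon is C4, and its sp3 carbon carrying the chain is C1. The forward step only has to remove H2 from a ring that gains aromaticity by doing so.

**18 ⇒ 8 + 13.** The bonds C1–C2 and C4–C5 of ring B are cut. This is the one pair of cuts that leaves the ether oxygen on a CH2 group next to a ketone (β-ketoester 8) and puts the chain on the β-carbon of an enal (13). Forward, C2 of 8 adds to 13 (14), the aryloxy carbon closes the ring on the aldehyde (15), and acid removes water, the tert-butyl group and the carboxyl carbon (16, 17, then 18). The gain is that the substitution pattern is fixed by the connectivity of the two partners rather than by directing effects on an arene.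

**8 ⇒ 6 + 7.** The O–CH2 bond, the future C4(ring B)–O bond, is cut. The hindered diaryl ether thereby reduces to the alkylation of phenol 6 with the commercial four-carbon chloride 7, a primary α-keto halide.

**6 ⇒ 5 ⇒ 2 + 4.** The saturated chain of the ring C half comes from the chalcone 5 by conjugate reduction, and 5 is cut at its Cα=Cβ bond into aldehyde 2 and methyl ketone 4. Only one partner can enolise and only one is an aldehyde, so the condensation cannot cross over. The 3-OH of 2 stays free throughout because it is the oxygen needed for the ether.

**2 ⇒ 1 and 4 ⇒ 3.** Benzyl groups are removed in the retrosynthetic sense. In 1 the 4-OH is the more acidic and can be benzylated alone, and in 3 both oxygens are benzylated.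

**13 ⇒ 11 + 12, and 11 ⇒ 4 + 9.** The C2=C3 bond of the enal is cut by a cross-metathesis transform into the terminal alkene 11 and 12. The Cα–CH2 bond of 11 is then cut to the enolate 10 of ketone 4 and 9. Ketone 4 therefore serves both halves of the molecule, which keeps the number of distinct building blocks at five.

## Alternatives that were turned down

**Alternative 1:** Both resorcinol rings A are dismantled, each at C1′–C2′ and C5′–C6′. This leads to the bis(alkynone) A1, in which the complete B–O–C ether bears two CH2CH2C(O)C≡CH arms, and to two molecules of the oxygenated diene A2.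
- **Forward key step.** A twofold [4+2] cycloaddition is followed by expulsion of one methoxy group per ring and desilylation, giving A3, which is O-benzylated on ring C and O-methylated on both 2′-oxygens.
- **What speaks for it.** It forms four C–C bonds and two rings in one operation, more than the chosen key step builds. The regiochemistry is secure, because the nucleophilic CH2 terminus of A2 pairs with the alkyne terminus. The chains arrive at the correct oxidation level, and a single benzyl group suffices.
- **What speaks against it.** The key step is spent on the part of the molecule that can be bought (3 already contains ring A). A1 still holds the hindered diaryl ether, which would have to come from a copper-mediated coupling of two ortho-oxygenated, electron-rich arenes. The terminal alkynones next to acidic CH2 groups are prone to conjugate addition and oligomerisation, and every loss is taken twice. A3 then needs cleavage of two methyl ethers while a third, on ring B and next to a second oxygen that can chelate a Lewis acid, must stay.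
- **Comparison.** Alternative 1 is stronger in bonds formed per step. The chosen strategy instead removes the aryl–O coupling altogether and never has to distinguish one methyl ether from another.

**Alternative 2:** Both aryl–Cβ bonds are cut, giving the dibromo diaryl ether A4 and two molecules of the arylcyclopropanol A5.
- **Forward key step.** A palladium catalyst with a bulky biarylphosphine and a carbonate base opens each cyclopropanol to a palladium homoenolate, and reductive elimination gives A6, which is the same structure as 20.
- **What speaks for it.** It is the shortest plan: the chain is installed at the right oxidation level, no aromatisation or late methylation is needed, and one hydrogenolysis finishes the synthesis. On step count it is clearly stronger than the chosen route.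
- **What speaks against it.** β-Hydride elimination of the homoenolate competes with reductive elimination. Oxidative addition into two electron-rich aryl bromides is slow, and both events must succeed in the same molecule. A4 is the real problem. Direct bromination of the parent ether would attack ring B para to the methoxy group (C6) and not para to the aryloxy group (C1). The halogens would therefore have to be present before the C–O coupling, which must then be carried out between two ortho-alkoxy partners without touching two C–Br bonds.
- **Comparison.** The chosen strategy is longer, but its ether bond is a simple phenol alkylation and the 1,3,4-pattern of ring B cannot come out wrong.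

**Alternative 3:** This is the mirror image of the chosen idea. Ring C is grown instead of ring B and is cut at C1–C6 and C2–C3 into the oxo-aldehyde A7 and the aryloxymethyl vinyl ketone A8 built on the ring B phenol.
- **Forward key step.** The pyrrolidine enamine of A7 adds to A8, and aldol condensation gives the 2-aryloxy-4-substituted cyclohexenone A9 (racemic). Dehydrogenation turns A9 into ring C with its free OH.
- **What speaks for it.** It shares the advantage of an sp3 C–O bond formation. It needs no late methylation, because the new phenol is the OH of the target. It also needs only four benzyl groups and no regioselective benzylation, so it is stronger by about two steps.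
- **What speaks against it.** A8 is both a polymerisable vinyl ketone and a ketone with an acidified aryloxymethyl position. It is therefore donor and acceptor at once and can consume itself under amine catalysis. Its preparation needs either an unstable halomethyl vinyl ketone or a vinyl-metal addition in the presence of an aryl ketone. The donor is an unstabilised aldehyde enamine that can also undergo self-aldol reaction.
- **Comparison.** In the chosen route the roles are separated: 8 is only a donor, stabilised and made from a commercial reagent, and 13 is only an acceptor, made by a dependable metathesis. The removable ester makes C2 the unambiguous Michael donor. The price is one methylation and one selective benzylation.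

Key step: step 8

Remark on the chemistry (assumption): the target is achiral and the only stereocentre of the route is erased in step 9. The amine catalyst is therefore chosen for its 1,4-selectivity and availability alone, and 14–18 are drawn with the configuration that its commercial (S)-enantiomer should favour.

Abbreviations in names:
- DBP = 2,4-bis(benzyloxy)phenyl.
- ArC = 2-(benzyloxy)-5-[3-(DBP)-3-oxopropyl]phenyl, that is, ring C with its chain, bound to the ether oxygen through its C1.

## Route

Step 1
Reactants: 1 3,4-dihydroxybenzaldehyde
Product: 2 4-(benzyloxy)-3-hydroxybenzaldehyde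
Conditions: BnBr (1.05 equiv), NaHCO3 (1.5 equiv), DMF, 40 °C
Reagents that add atoms: benzyl bromide, BrCc1ccccc1
Why: Williamson ether synthesis under weak-base control; the 4-OH is para to the formyl group and clearly the more acidic, so hydrogencarbonate ionises only this oxygen and one equivalent of halide should alkylate it, leaving the 3-OH that later becomes the ether oxygen.

Step 2
Reactants: 3 2,4-dihydroxyacetophenone
Product: 4 1-[2,4-bis(benzyloxy)phenyl]ethan-1-one
Conditions: BnBr (2.3 equiv), K2CO3 (3 equiv), DMF, 70 °C
Reagents that add atoms: benzyl bromide, BrCc1ccccc1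
Why: Twofold Williamson etherification; the chelated 2-OH reacts more slowly than the 4-OH, hence excess halide, a dipolar solvent and heat. Compound 4 feeds both halves of the molecule (steps 3 and 6).

Step 3
Reactants: 2 4-(benzyloxy)-3-hydroxybenzaldehyde; 4 1-[2,4-bis(benzyloxy)phenyl]ethan-1-one
Product: 5 (E)-3-[4-(benzyloxy)-3-hydroxyphenyl]-1-[2,4-bis(benzyloxy)phenyl]prop-2-en-1-one
Conditions: KOH (5 equiv), EtOH, rt → 45 °C; then 1 M HCl
Reagents that add atoms: none
Why: Claisen–Schmidt condensation; only 4 can enolise and only 2 is an aldehyde, and E1cB loss of water gives the conjugated (E)-enone as the thermodynamic product. The phenoxide of 2 sits meta to the formyl group and cannot quench its electrophilicity by resonance, so the 3-OH needs no protection.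

Step 4
Reactants: 5 (E)-3-[4-(benzyloxy)-3-hydroxyphenyl]-1-[2,4-bis(benzyloxy)phenyl]prop-2-en-1-one
Product: 6 3-[4-(benzyloxy)-3-hydroxyphenyl]-1-[2,4-bis(benzyloxy)phenyl]propan-1-one
Conditions: H2 (4 atm), RhCl(PPh3)3 (5 mol %), toluene/EtOH 1:1, 50 °C
Reagents that add atoms: none
Why: Homogeneous hydrogenation; RhCl(PPh3)3 saturates the disubstituted enone C=C by olefin coordination and hydride insertion and offers no path for C–O hydrogenolysis, so the three benzyl ethers and the aryl ketone should remain.

Step 5
Reactants: 6 3-[4-(benzyloxy)-3-hydroxyphenyl]-1-[2,4-bis(benzyloxy)phenyl]propan-1-one; 7 tert-butyl 4-chloro-3-oxobutanoate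
Product: 8 tert-butyl 4-{2-(benzyloxy)-5-[3-(2,4-bis(benzyloxy)phenyl)-3-oxopropyl]phenoxy}-3-oxobutanoate
Conditions: NaH (2.1 equiv; 6 and 7 deprotonated separately, then combined), THF/DMF, 0 → 40 °C; then cold 1 M HCl
Reagents that add atoms: none
Why: Williamson-type SN2 displacement of a primary α-keto chloride by a phenoxide, following the usual two-equivalent-base protocol for 4-alkoxy- and 4-aryloxyacetoacetates, in which the second equivalent holds 7 and then 8 as enolates. This step makes the future C4(ring B)–O bond at an sp3 carbon; with the base measured out, the much less acidic aryl ketone of 6 is not deprotonated.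

Step 6
Reactants: 4 1-[2,4-bis(benzyloxy)phenyl]ethan-1-one; 9 allyl bromide
Product: 11 1-[2,4-bis(benzyloxy)phenyl]pent-4-en-1-one, via lithium enolate 10 (not isolated)
Conditions: LiN(i-Pr)2 (1.05 equiv), THF, −78 °C; then 9 (1.1 equiv), −78 → 0 °C
Reagents that add atoms: none
Why: Kinetic enolate alkylation; the methyl ketone has a single enolisable side, deprotonation to 10 is complete before the reactive allylic halide is added, and the low temperature limits proton exchange and a second allylation.

Step 7
Reactants: 11 1-[2,4-bis(benzyloxy)phenyl]pent-4-en-1-one; 12 (E)-crotonaldehyde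
Product: 13 (E)-6-[2,4-bis(benzyloxy)phenyl]-6-oxohex-2-enal
Conditions: 12 (5 equiv), second-generation Grubbs catalyst RuCl2(=CHPh)(PCy3)(SIMes) (3 mol %), CH2Cl2, 40 °C
Reagents that add atoms: none
Why: Olefin cross-metathesis of a reactive terminal alkene with an electron-poor enal that hardly homodimerises; excess 12 and escape of the volatile alkene drive the reaction, and the conjugated product forms as the (E)-isomer under thermodynamic control. Ketone and benzyl ethers are inert to the ruthenium carbene.

Step 8
Reactants: 8 tert-butyl 4-{2-(benzyloxy)-5-[3-(2,4-bis(benzyloxy)phenyl)-3-oxopropyl]phenoxy}-3-oxobutanoate; 13 (E)-6-[2,4-bis(benzyloxy)phenyl]-6-oxohex-2-enal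
Product: 18 (5R)-2-(ArC-oxy)-5-[3-(DBP)-3-oxopropyl]cyclohex-2-en-1-one, via Michael adduct 14 (not isolated), via cyclic aldol 15 (not isolated), via enone ester 16 (not isolated), via keto acid 17 (not isolated)
Conditions: 13 (1.2 equiv), (S)-α,α-diphenylprolinol trimethylsilyl ether (20 mol %), PhCO2H (20 mol %), toluene, rt; then TsOH·H2O (50 mol %), 80 °C
Reagents that add atoms: none
Why: The secondary amine condenses with 13 to the (E)-iminium ion, whose LUMO is lowered and whose CPh2(OSiMe3) group hinders attack at C1 (no Knoevenagel path) and covers one face of C3. The enol of 8 reacts through C2, its only doubly activated carbon, at C3 of the iminium ion (ring B bond C1–C2), and hydrolysis of the resulting enamine releases the catalyst and 14. The ketone of 14 then enolises towards the aryloxy-bearing C4, which the oxygen substituent acidifies, and this carbon attacks the aldehyde in a 6-(enolendo)-exo-trig aldol closure (ring B bond C4–C5) to 15, the only ring closed in the step. Toluenesulfonic acid at 80 °C dehydrates 15 to 16, cleaves the tert-butyl ester by an E1 path to 17, and 17 decarboxylates through the usual cyclic transition state to 18. The closest known reaction type is the amine-catalysed Michael–aldol–decarboxylation sequence of tert-butyl acetoacetate with aliphatic enals to 5-substituted cyclohex-2-enones, supported by the Michael–aldol domino of 4-chloroacetoacetates, which shows that a heteroatom-bearing C4 takes part in the aldol step. The one lasting stereocentre (C5 of 18, the future C1 of ring B) is set in the Michael step by the shielding group of the catalyst and should be (R); its sense is irrelevant because step 9 erases it, and the other centres of 14–17 are lost within the step. The selectivity required is constitutional, C2 as Michael donor and C4 as aldol donor, and it is secured because C2 is by far the most acidic site whereas closure from C2 would give a four-membered ring; the two aryl ketones are electron-rich and flanked by an ortho-benzyloxy group and so are poor partners for enamine formation or aldol attack. The 2-aryloxyenone should resist acid hydrolysis because protonation at C3 would place a cation next to the carbonyl group, and aryl benzyl ethers tolerate substoichiometric sulfonic acid in toluene.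

Step 9
Reactants: 18 (5R)-2-(ArC-oxy)-5-[3-(DBP)-3-oxopropyl]cyclohex-2-en-1-one
Product: 19 3-[4-(ArC-oxy)-3-hydroxyphenyl]-1-(DBP)propan-1-one
Conditions: Pd(OCOCF3)2 (10 mol %), 2-(dimethylamino)pyridine (20 mol %), TsOH·H2O (40 mol %), O2 (1 atm), DMSO, 80 °C
Reagents that add atoms: none
Why: Palladium-catalysed aerobic dehydrogenation of a cyclohexenone to a phenol; divalent palladium forms the C6 enolate, β-hydride elimination of the C5 hydrogen gives the cross-conjugated dienone, which tautomerises irreversibly to the phenol, and O2 reoxidises zerovalent palladium. The open-chain aryl ketones lack this aromatic driving force and should react more slowly, and any double bond introduced there would be saturated again in step 11.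

Step 10
Reactants: 19 3-[4-(ArC-oxy)-3-hydroxyphenyl]-1-(DBP)propan-1-one
Product: 20 penta-O-benzylverbenachalcone, 3-[4-(ArC-oxy)-3-methoxyphenyl]-1-(DBP)propan-1-one
Conditions: CH3I (2 equiv), K2CO3 (2 equiv), DMF, rt
Reagents that add atoms: iodomethane, CI
Why: Williamson methylation of the only free phenol of 19; carbonate does not enolise the aryl ketones, so C-methylation is not expected.

Step 11
Reactants: 20 penta-O-benzylverbenachalcone
Product: 21 verbenachalcone
Conditions: H2 (1 atm), 10% Pd/C, THF/MeOH, rt
Reagents that add atoms: none
Why: Catalytic hydrogenolysis of five aryl benzyl ethers under neutral conditions; the diaryl ether and the methyl ether are inert. The ketones are electron-rich, become chelated to the liberated 2′-OH groups, and should resist reduction at atmospheric pressure in a neutral solvent.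

## Compound list

1 | 3,4-dihydroxybenzaldehyde | O=Cc1ccc(O)c(O)c1 | starting material
2 | 4-(benzyloxy)-3-hydroxybenzaldehyde | O=Cc1ccc(OCc2ccccc2)c(O)c1 | intermediate
3 | 2,4-dihydroxyacetophenone | CC(=O)c1ccc(O)cc1O | starting material
4 | 1-[2,4-bis(benzyloxy)phenyl]ethan-1-one | CC(=O)c1ccc(OCc2ccccc2)cc1OCc1ccccc1 | intermediate
5 | (E)-3-[4-(benzyloxy)-3-hydroxyphenyl]-1-[2,4-bis(benzyloxy)phenyl]prop-2-en-1-one | O=C(/C=C/c1ccc(OCc2ccccc2)c(O)c1)c1ccc(OCc2ccccc2)cc1OCc1ccccc1 | intermediate
6 | 3-[4-(benzyloxy)-3-hydroxyphenyl]-1-[2,4-bis(benzyloxy)phenyl]propan-1-one | O=C(CCc1ccc(OCc2ccccc2)c(O)c1)c1ccc(OCc2ccccc2)cc1OCc1ccccc1 | intermediate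
7 | tert-butyl 4-chloro-3-oxobutanoate | CC(C)(C)OC(=O)CC(=O)CCl | starting material
8 | tert-butyl 4-{2-(benzyloxy)-5-[3-(2,4-bis(benzyloxy)phenyl)-3-oxopropyl]phenoxy}-3-oxobutanoate | CC(C)(C)OC(=O)CC(=O)COc1cc(CCC(=O)c2ccc(OCc3ccccc3)cc2OCc2ccccc2)ccc1OCc1ccccc1 | intermediate
9 | allyl bromide (3-bromoprop-1-ene) | C=CCBr | starting material
10 | lithium enolate of 4, lithium 1-[2,4-bis(benzyloxy)phenyl]ethen-1-olate | [Li+].[O-]C(=C)c1ccc(OCc2ccccc2)cc1OCc1ccccc1 | intermediate
11 | 1-[2,4-bis(benzyloxy)phenyl]pent-4-en-1-one | C=CCCC(=O)c1ccc(OCc2ccccc2)cc1OCc1ccccc1 | intermediate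
12 | (E)-crotonaldehyde | C/C=C/C=O | starting material
13 | (E)-6-[2,4-bis(benzyloxy)phenyl]-6-oxohex-2-enal | O=C/C=C/CCC(=O)c1ccc(OCc2ccccc2)cc1OCc1ccccc1 | intermediate
14 | tert-butyl (3R)-2-[(ArC-oxy)acetyl]-6-(DBP)-6-oxo-3-(2-oxoethyl)hexanoate (C2 epimers) | CC(C)(C)OC(=O)C(C(=O)COc1cc(CCC(=O)c2ccc(OCc3ccccc3)cc2OCc2ccccc2)ccc1OCc1ccccc1)[C@@H](CC=O)CCC(=O)c1ccc(OCc2ccccc2)cc1OCc1ccccc1 | intermediate
15 | tert-butyl (6R)-3-(ArC-oxy)-4-hydroxy-2-oxo-6-[3-(DBP)-3-oxopropyl]cyclohexane-1-carboxylate (mixture at C1, C3, C4) | CC(C)(C)OC(=O)C1C(=O)C(Oc2cc(CCC(=O)c3ccc(OCc4ccccc4)cc3OCc3ccccc3)ccc2OCc2ccccc2)C(O)C[C@H]1CCC(=O)c1ccc(OCc2ccccc2)cc1OCc1ccccc1 | intermediate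
16 | tert-butyl (6R)-3-(ArC-oxy)-2-oxo-6-[3-(DBP)-3-oxopropyl]cyclohex-3-ene-1-carboxylate (C1 epimers) | CC(C)(C)OC(=O)C1C(=O)C(Oc2cc(CCC(=O)c3ccc(OCc4ccccc4)cc3OCc3ccccc3)ccc2OCc2ccccc2)=CC[C@H]1CCC(=O)c1ccc(OCc2ccccc2)cc1OCc1ccccc1 | intermediate
17 | (6R)-3-(ArC-oxy)-2-oxo-6-[3-(DBP)-3-oxopropyl]cyclohex-3-ene-1-carboxylic acid (C1 epimers) | OC(=O)C1C(=O)C(Oc2cc(CCC(=O)c3ccc(OCc4ccccc4)cc3OCc3ccccc3)ccc2OCc2ccccc2)=CC[C@H]1CCC(=O)c1ccc(OCc2ccccc2)cc1OCc1ccccc1 | intermediate
18 | (5R)-2-(ArC-oxy)-5-[3-(DBP)-3-oxopropyl]cyclohex-2-en-1-one | O=C1C[C@H](CCC(=O)c2ccc(OCc3ccccc3)cc2OCc2ccccc2)CC=C1Oc1cc(CCC(=O)c2ccc(OCc3ccccc3)cc2OCc2ccccc2)ccc1OCc1ccccc1 | intermediate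
19 | 3-[4-(ArC-oxy)-3-hydroxyphenyl]-1-(DBP)propan-1-one | Oc1cc(CCC(=O)c2ccc(OCc3ccccc3)cc2OCc2ccccc2)ccc1Oc1cc(CCC(=O)c2ccc(OCc3ccccc3)cc2OCc2ccccc2)ccc1OCc1ccccc1 | intermediate
20 | penta-O-benzylverbenachalcone | COc1cc(CCC(=O)c2ccc(OCc3ccccc3)cc2OCc2ccccc2)ccc1Oc1cc(CCC(=O)c2ccc(OCc3ccccc3)cc2OCc2ccccc2)ccc1OCc1ccccc1 | intermediate
21 | verbenachalcone | COc1cc(CCC(=O)c2ccc(O)cc2O)ccc1Oc1cc(CCC(=O)c2ccc(O)cc2O)ccc1O | target

## Step count and least certain steps

Total step count: 11.

Longest linear sequence: 8 steps (1 → 2 → 5 → 6 → 8 → 18 → 19 → 20 → 21). The sequence from 3 through 4 is equally long. The enal branch (3 → 4 → 11 → 13) joins at step 8.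

**Step 8 (key step).** Several processes could divert the cascade.
- The Michael adduct may be held reversibly as a cyclic hemiacetal.
- The α-carbon of the chain ketone may close a five-membered ring on the aldehyde before the aryloxy carbon does.
- The double bond of the enal may migrate along the chain through dienamine formation.
- In the hot acidic phase, the aryloxy ketone may undergo cyclodehydration onto the free ortho position of ring C, or the benzyl ethers ortho to the ketones may be lost.
- The size of 8 may also slow the bimolecular step.

The fallback sets out from 13 and 6 and returns at 18, and it brings the ether oxygen in after the ring has been made. Enal 13 is annulated under the same amine/acid regime with commercial tert-butyl acetoacetate, the parent case of this reaction. This should give (5R)-5-[3-(DBP)-3-oxopropyl]cyclohex-2-en-1-one F1. Weitz–Scheffer epoxidation (H2O2, NaOH, MeOH, 0 °C) should then give (5R)-2,3-epoxy-5-[3-(DBP)-3-oxopropyl]cyclohexan-1-one F2. Phenol 6 with K2CO3 in DMF opens the epoxide at the carbonyl-activated C2, the β-hydroxy ketone loses water by E1cB, and 18 results.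

**Step 9.** Palladation at C6 may be slow next to the donor-substituted enone. The catalyst may aggregate to inactive metal before conversion is complete. The two open-chain ketones may be dehydrogenated to a varying extent, which would give mixtures at this stage.

The fallback sets out from 18 and returns at 21, and it replaces selective oxidation by exhaustive oxidation. Me3SiOSO2CF3 and Et3N (CH2Cl2, 0 °C) convert all three ketones into the tris(trimethylsilyl enol ether) of 18 F3. A threefold Saegusa–Ito oxidation with Pd(OAc)2 in MeCN aromatises the ring and turns both chains into enones, giving the bis-chalcone phenol F4. Methylation (CH3I, K2CO3) gives the bis-chalcone methyl ether F5. The hydrogenation of step 11 (H2, Pd/C) then saturates both C=C bonds while removing the five benzyl groups, so the target 21 is reached directly.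

**Step 5.** Base-induced self-condensation of 7 may compete with the substitution. Displacement at the chloride is slow once 7 is present as its enolate, so material may be lost to oligomerisation or the conversion of 6 may stay incomplete.

The fallback sets out from 6 and returns at 8, and it builds the ketoester by acylation instead of alkylation. Phenol 6 is alkylated with methyl bromoacetate (K2CO3, acetone) to the methyl aryloxyacetate F6. Saponification (LiOH, THF/H2O) gives the aryloxyacetic acid F7, and 1,1′-carbonyldiimidazole converts this into the acyl imidazolide F8. Treatment with Mg(O2CCH2CO2t-Bu)2 in THF (Masamune–Brooks homologation) adds the malonate carbon and decarboxylates to 8 under neutral conditions that leave the aryl ketone untouched.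

**Step 4.** Coordination of the electron-rich, conjugated and sterically shielded double bond to rhodium may be slow, and the free phenol may inhibit the catalyst. Long reaction times or incomplete saturation could follow.

The fallback sets out from 5 and returns at 6, and it replaces hydrogen activation by conjugate hydride delivery. It uses [(Ph3P)CuH]6 (3 mol %), polymethylhydrosiloxane and t-BuOH in toluene at rt. The copper enolate is protonated in situ, and a Bu4NF work-up frees any silylated phenol. No new isolable compound arises (F0).

**Step 6.** Proton exchange between the product and the unreacted enolate may lead to a second allylation and to recovered 4.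

The fallback sets out from 4 and returns at 11, and it makes mono-allylation structural. Claisen condensation of 4 with diallyl carbonate (NaH, THF, reflux) gives allyl 3-(DBP)-3-oxopropanoate F9. Pd(PPh3)4 (3 mol %, THF, rt) then triggers the decarboxylative allylation of the Tsuji–Trost type, which transfers exactly one allyl group to the α-carbon.

## Further compounds

F1 | step 8 | (5R)-5-[3-(2,4-bis(benzyloxy)phenyl)-3-oxopropyl]cyclohex-2-en-1-one | O=C1C[C@H](CCC(=O)c2ccc(OCc3ccccc3)cc2OCc2ccccc2)CC=C1
F2 | step 8 | (5R)-2,3-epoxy-5-[3-(2,4-bis(benzyloxy)phenyl)-3-oxopropyl]cyclohexan-1-one (epoxide diastereomers) | O=C1C[C@H](CCC(=O)c2ccc(OCc3ccccc3)cc2OCc2ccccc2)CC2OC12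
F3 | step 9 | tris(trimethylsilyl enol ether) of 18 (ring 2-silyloxy-1,3-diene, two (Z)-aryl silyl enol ethers, ring stereocentre as in 18) | C[Si](C)(C)OC1=C[C@H](C/C=C(\O[Si](C)(C)C)c2ccc(OCc3ccccc3)cc2OCc2ccccc2)CC=C1Oc1cc(C/C=C(\O[Si](C)(C)C)c2ccc(OCc3ccccc3)cc2OCc2ccccc2)ccc1OCc1ccccc1
F4 | step 9 | bis-chalcone phenol, the (E,E)-didehydro analogue of 19 | Oc1cc(/C=C/C(=O)c2ccc(OCc3ccccc3)cc2OCc2ccccc2)ccc1Oc1cc(/C=C/C(=O)c2ccc(OCc3ccccc3)cc2OCc2ccccc2)ccc1OCc1ccccc1
F5 | step 9 | bis-chalcone methyl ether, the (E,E)-didehydro analogue of 20 | COc1cc(/C=C/C(=O)c2ccc(OCc3ccccc3)cc2OCc2ccccc2)ccc1Oc1cc(/C=C/C(=O)c2ccc(OCc3ccccc3)cc2OCc2ccccc2)ccc1OCc1ccccc1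
F6 | step 5 | methyl 2-{2-(benzyloxy)-5-[3-(2,4-bis(benzyloxy)phenyl)-3-oxopropyl]phenoxy}acetate | COC(=O)COc1cc(CCC(=O)c2ccc(OCc3ccccc3)cc2OCc2ccccc2)ccc1OCc1ccccc1
F7 | step 5 | 2-{2-(benzyloxy)-5-[3-(2,4-bis(benzyloxy)phenyl)-3-oxopropyl]phenoxy}acetic acid | OC(=O)COc1cc(CCC(=O)c2ccc(OCc3ccccc3)cc2OCc2ccccc2)ccc1OCc1ccccc1
F8 | step 5 | 1-(imidazol-1-yl)-2-{2-(benzyloxy)-5-[3-(2,4-bis(benzyloxy)phenyl)-3-oxopropyl]phenoxy}ethan-1-one | O=C(COc1cc(CCC(=O)c2ccc(OCc3ccccc3)cc2OCc2ccccc2)ccc1OCc1ccccc1)n1ccnc1
F0 | step 4 | none | none
F9 | step 6 | allyl 3-[2,4-bis(benzyloxy)phenyl]-3-oxopropanoate | C=CCOC(=O)CC(=O)c1ccc(OCc2ccccc2)cc1OCc1ccccc1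
A1 | alternative 1 | 5-{4-[2-(benzyloxy)-5-(3-oxopent-4-yn-1-yl)phenoxy]-3-methoxyphenyl}pent-1-yn-3-one | COc1cc(CCC(=O)C#C)ccc1Oc1cc(CCC(=O)C#C)ccc1OCc1ccccc1
A2 | alternative 1 | 1,1-dimethoxy-3-(trimethylsilyloxy)buta-1,3-diene | COC(OC)=CC(=C)O[Si](C)(C)C
A3 | alternative 1 | O-benzyl-2′,2″-di-O-methylverbenachalcone | COc1cc(CCC(=O)c2ccc(O)cc2OC)ccc1Oc1cc(CCC(=O)c2ccc(O)cc2OC)ccc1OCc1ccccc1
A4 | alternative 2 | 1-(benzyloxy)-4-bromo-2-(4-bromo-2-methoxyphenoxy)benzene | COc1cc(Br)ccc1Oc1cc(Br)ccc1OCc1ccccc1
A5 | alternative 2 | 1-[2,4-bis(benzyloxy)phenyl]cyclopropan-1-ol | OC1(CC1)c1ccc(OCc2ccccc2)cc1OCc1ccccc1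
A6 | alternative 2 | penta-O-benzylverbenachalcone (same structure as 20) | COc1cc(CCC(=O)c2ccc(OCc3ccccc3)cc2OCc2ccccc2)ccc1Oc1cc(CCC(=O)c2ccc(OCc3ccccc3)cc2OCc2ccccc2)ccc1OCc1ccccc1
A7 | alternative 3 | 5-[2,4-bis(benzyloxy)phenyl]-5-oxopentanal | O=CCCCC(=O)c1ccc(OCc2ccccc2)cc1OCc1ccccc1
A8 | alternative 3 | 1-{4-[3-(2,4-bis(benzyloxy)phenyl)-3-oxopropyl]-2-methoxyphenoxy}but-3-en-2-one | C=CC(=O)COc1ccc(CCC(=O)c2ccc(OCc3ccccc3)cc2OCc2ccccc2)cc1OC
A9 | alternative 3 | 2-aryloxy-4-[3-(2,4-bis(benzyloxy)phenyl)-3-oxopropyl]cyclohex-2-en-1-one (racemic, one enantiomer drawn) | COc1cc(CCC(=O)c2ccc(OCc3ccccc3)cc2OCc2ccccc2)ccc1OC1=C[C@@H](CCC(=O)c2ccc(OCc3ccccc3)cc2OCc2ccccc2)CCC1=O
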